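Numbering runs along the heptane chain from the catechol ring (ring A, C1) to the 4-hydroxyphenyl ring (ring B, C7). The route rests on cutting C5–C6. The key step exploits the C6=C7 styrene unit on ring B as its own handle. In one operation a visible-light palladium-catalysed alkyl Heck reaction adds a C5 radical to the CH2 terminus of a 4-silyloxystyrene and restores the alkene as the E isomer, so no vinyl halide or vinyl metal is needed. Its precursor is an (S)-3-acetoxyalkyl bromide, assembled in one flask from a catechol-derived benzyl Grignard reagent, (R)-2-(2-bromoethyl)oxirane (source of the C3 stereocentre) and acetic anhydride. Silyl ethers are the only protecting groups.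

Key step: step 5

Assumption: (R)-2-(2-bromoethyl)oxirane and tert-butyldimethyl(4-vinylphenoxy)silane are taken as catalogue compounds; the epoxide is otherwise available by hydrolytic kinetic resolution of the racemate.

Step 1
Reactants: 1 3,4-dihydroxybenzaldehyde
Product: 2 3,4-bis(tert-butyldimethylsilyloxy)benzaldehyde
Conditions: TBSCl (2.4 equiv), imidazole (5 equiv), DMF, 0 °C → rt
Reagents that add atoms: tert-butyldimethylsilyl chloride, CC(C)(C)[Si](C)(C)Cl
Why: Imidazole-promoted silylation converts both phenols into TBS ethers without touching the aldehyde, and these ethers should survive the Grignard, acetylation and palladium steps yet leave under buffered fluoride.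

Step 2
Reactants: 2 3,4-bis(tert-butyldimethylsilyloxy)benzaldehyde
Product: 3 [3,4-bis(tert-butyldimethylsilyloxy)phenyl]methanol
Conditions: NaBH4, EtOH/THF, 0 °C, 30 min
Reagents that add atoms: none
Why: Hydride reduction of the aromatic aldehyde with NaBH4 is fast at 0 °C, and the short reaction time should keep the base-sensitive aryl silyl ethers intact.

Step 3
Reactants: 3 [3,4-bis(tert-butyldimethylsilyloxy)phenyl]methanol
Product: 5 4-(chloromethyl)-1,2-bis(tert-butyldimethylsilyloxy)benzene, via benzylic mesylate 4 (not isolated)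
Conditions: MsCl, Et3N, LiCl, THF, 0 °C → rt; used at once
Reagents that add atoms: lithium chloride, [Li+].[Cl-]; methanesulfonyl chloride, CS(=O)(=O)Cl (its chloride joins the same pool)
Why: Mesylation followed by SN2 displacement of the electron-rich benzylic mesylate by chloride in the same flask gives the benzylic chloride under non-acidic conditions that spare the silyl ethers.

Step 4
Reactants: 5 4-(chloromethyl)-1,2-bis(tert-butyldimethylsilyloxy)benzene, 6 (R)-2-(2-bromoethyl)oxirane
Product: 9 (S)-1-bromo-5-[3,4-bis(tert-butyldimethylsilyloxy)phenyl]pentan-3-yl acetate, via Grignard reagent 7 (not isolated), via chloromagnesium alkoxide 8 (not isolated)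
Conditions: Mg turnings, THF, 0 °C (slow addition of 5); then 6, CuI (10 mol %), THF, −40 → −20 °C; then Ac2O (3 equiv), DMAP (10 mol %), −20 °C → rt
Reagents that add atoms: acetic anhydride, CC(=O)OC(C)=O
Why: Magnesium insertion gives the benzylic Grignard reagent, whose copper-catalysed SN2 opening of the epoxide at its unsubstituted carbon should outpace substitution of the primary bromide at −40 °C and does not break the C–O bond of the stereocentre, so the (R)-epoxide delivers the C3 configuration of the target (descriptor S here only because CH2CH2Br outranks the arylethyl arm), and the magnesium alkoxide is acetylated in the same flask by DMAP-catalysed acyl transfer.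

Step 5
Reactants: 9 (S)-1-bromo-5-[3,4-bis(tert-butyldimethylsilyloxy)phenyl]pentan-3-yl acetate, 10 tert-butyldimethyl(4-vinylphenoxy)silane
Product: 11 (3R,6E)-1-[3,4-bis(tert-butyldimethylsilyloxy)phenyl]-7-[4-(tert-butyldimethylsilyloxy)phenyl]hept-6-en-3-yl acetate
Conditions: PdCl2(PPh3)2 (5 mol %), Xantphos (6 mol %), KOAc (1.5 equiv), 10 (3 equiv), DMA, blue LEDs (450 nm), rt, under argon
Reagents that add atoms: none
Why: Visible-light palladium-catalysed alkyl Heck reaction (radical–polar hybrid Mizoroki–Heck coupling of an unactivated primary alkyl bromide with a vinylarene, a known reaction type): photoexcited zerovalent palladium–Xantphos abstracts bromine from C5 of 9, giving a primary C5 radical and a monovalent palladium bromide. The radical adds to the unsubstituted vinyl carbon of 10, which becomes C6, so the C5–C6 bond is formed and the spin lands on benzylic C7, stabilised by the para-silyloxyphenyl ring B; recombination with monovalent palladium gives a divalent benzylpalladium bromide. Syn β-hydride elimination of a C6 hydrogen releases 11, and KOAc removes HBr to return zerovalent palladium. No ring is closed and no stereocentre is created; the only new stereoelement, the C6=C7 geometry, is set as E in the β-hydride elimination through the conformer with ring B and the C5 chain anti, and E is also the thermodynamic isomer. The step needs regioselectivity for the CH2 terminus (secured by the benzylic stabilisation), preference for intermolecular addition over β-hydride loss at C4 or 1,5-hydrogen shift from benzylic C1 (secured by three equivalents of the electron-rich styrene), and mild neutral conditions for the acetate and aryl silyl ethers (KOAc, room temperature). The C3 stereocentre is two carbons from the radical site and carries over unchanged.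

Step 6
Reactants: 11 (3R,6E)-1-[3,4-bis(tert-butyldimethylsilyloxy)phenyl]-7-[4-(tert-butyldimethylsilyloxy)phenyl]hept-6-en-3-yl acetate
Product: 12 (3R,6E)-1-(3,4-dihydroxyphenyl)-7-(4-hydroxyphenyl)hept-6-en-3-yl acetate
Conditions: TBAF (3.6 equiv), AcOH (4 equiv), THF, 0 °C → rt, under argon
Reagents that add atoms: none
Why: Fluoride-induced cleavage of the three aryl Si–O bonds is fast at 0 °C and acetic acid protonates each phenoxide as it forms, so the secondary acetate should be neither transesterified nor hydrolysed, the catechol is not oxidised, and the stereocentre and the E-alkene are unaffected.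

Compound list
1 | 3,4-dihydroxybenzaldehyde | O=Cc1ccc(O)c(O)c1 | starting material
2 | 3,4-bis(tert-butyldimethylsilyloxy)benzaldehyde | O=Cc1ccc(O[Si](C)(C)C(C)(C)C)c(O[Si](C)(C)C(C)(C)C)c1 | intermediate
3 | [3,4-bis(tert-butyldimethylsilyloxy)phenyl]methanol | OCc1ccc(O[Si](C)(C)C(C)(C)C)c(O[Si](C)(C)C(C)(C)C)c1 | intermediate
4 | 3,4-bis(tert-butyldimethylsilyloxy)benzyl methanesulfonate | CS(=O)(=O)OCc1ccc(O[Si](C)(C)C(C)(C)C)c(O[Si](C)(C)C(C)(C)C)c1 | intermediate
5 | 4-(chloromethyl)-1,2-bis(tert-butyldimethylsilyloxy)benzene | ClCc1ccc(O[Si](C)(C)C(C)(C)C)c(O[Si](C)(C)C(C)(C)C)c1 | intermediate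
6 | (R)-2-(2-bromoethyl)oxirane | BrCC[C@@H]1CO1 | starting material
7 | [3,4-bis(tert-butyldimethylsilyloxy)benzyl]magnesium chloride | Cl[Mg]Cc1ccc(O[Si](C)(C)C(C)(C)C)c(O[Si](C)(C)C(C)(C)C)c1 | intermediate
8 | chloromagnesium (S)-1-bromo-5-[3,4-bis(tert-butyldimethylsilyloxy)phenyl]pentan-3-olate | Cl[Mg]O[C@H](CCBr)CCc1ccc(O[Si](C)(C)C(C)(C)C)c(O[Si](C)(C)C(C)(C)C)c1 | intermediate
9 | (S)-1-bromo-5-[3,4-bis(tert-butyldimethylsilyloxy)phenyl]pentan-3-yl acetate | CC(=O)O[C@H](CCBr)CCc1ccc(O[Si](C)(C)C(C)(C)C)c(O[Si](C)(C)C(C)(C)C)c1 | intermediate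
10 | tert-butyldimethyl(4-vinylphenoxy)silane | C=Cc1ccc(O[Si](C)(C)C(C)(C)C)cc1 | starting material
11 | (3R,6E)-1-[3,4-bis(tert-butyldimethylsilyloxy)phenyl]-7-[4-(tert-butyldimethylsilyloxy)phenyl]hept-6-en-3-yl acetate | CC(=O)O[C@H](CC/C=C/c1ccc(O[Si](C)(C)C(C)(C)C)cc1)CCc1ccc(O[Si](C)(C)C(C)(C)C)c(O[Si](C)(C)C(C)(C)C)c1 | intermediate
12 | (3R,6E)-1-(3,4-dihydroxyphenyl)-7-(4-hydroxyphenyl)hept-6-en-3-yl acetate | CC(=O)O[C@H](CC/C=C/c1ccc(O)cc1)CCc1ccc(O)c(O)c1 | target

Total step count: 6. Longest linear sequence: 6 steps (1 → 12; compounds 6 and 10 are purchased).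

Steps most likely to fail

Step 5. The C5 radical may be translocated to benzylic C1 by 1,5-hydrogen shift or lost by β-hydride elimination at C4 before it adds to the styrene, and the product alkene may partly isomerise from E to Z under irradiation. The fallback is a polar alkyl–alkenyl cross-coupling that never passes through a free C5 radical, and it sets out from 9. Purchased tert-butyl(4-ethynylphenoxy)dimethylsilane F1 is hydrozirconated with Cp2Zr(H)Cl (THF, rt) to the (E)-alkenylzirconocene chloride F2, by syn addition with zirconium at the terminal carbon. F2 is then coupled with 9 under Pd(acac)2 (2.5 mol %), LiBr, THF/NMP, 55 °C (Negishi-type coupling of a primary alkyl bromide). This forms the same C5–C6 bond and comes back to the route at 11.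

Step 4. Wurtz homocoupling may consume the electron-rich benzylic chloride during magnesium insertion, and magnesium halide may open the epoxide to a halohydrin or the organometallic may attack the C–Br bond. The fallback sets out from 5 and uses it in its natural polarity, as an electrophile. The dianion of methyl acetoacetate (NaH, then n-BuLi, THF, 0 °C) is alkylated at its terminal carbon by 5 to give methyl 5-[3,4-bis(tert-butyldimethylsilyloxy)phenyl]-3-oxopentanoate F3. Noyori hydrogenation (RuCl2[(S)-BINAP], H2, MeOH) sets C3 under catalyst control and gives methyl (S)-5-[3,4-bis(tert-butyldimethylsilyloxy)phenyl]-3-hydroxypentanoate F4. LiBH4 (THF) gives (S)-5-[3,4-bis(tert-butyldimethylsilyloxy)phenyl]pentane-1,3-diol F5. Primary-selective Appel bromination (CBr4, PPh3, CH2Cl2, −30 °C) gives (S)-1-bromo-5-[3,4-bis(tert-butyldimethylsilyloxy)phenyl]pentan-3-ol F6. Ac2O, pyridine and DMAP then return to the route at 9.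

Step 6. Phenoxides set free by fluoride may transfer or remove the acetyl group (acyl scrambling between the alkyl and aryl oxygens), and the free catechol may oxidise during work-up. The fallback sets out from 11. TBAF (THF, 0 °C) followed in the same flask by Ac2O/pyridine traps every phenoxide as its acetate and gives (3R,6E)-1-(3,4-diacetoxyphenyl)-7-(4-acetoxyphenyl)hept-6-en-3-yl acetate F7, which erases any scrambling. Chemoselective solvolysis of the three aryl acetates (NH4OAc, MeOH/H2O, rt), to which the far less electrophilic secondary alkyl acetate should be inert, comes back to the route at 12.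

Further compounds
F1 | step 5 | tert-butyl(4-ethynylphenoxy)dimethylsilane | C#Cc1ccc(O[Si](C)(C)C(C)(C)C)cc1
F2 | step 5 | chlorobis(cyclopentadienyl)[(E)-2-[4-(tert-butyldimethylsilyloxy)phenyl]ethenyl]zirconium | Cl[Zr](/C=C/c1ccc(O[Si](C)(C)C(C)(C)C)cc1)(C1C=CC=C1)C1C=CC=C1
F3 | step 4 | methyl 5-[3,4-bis(tert-butyldimethylsilyloxy)phenyl]-3-oxopentanoate | COC(=O)CC(=O)CCc1ccc(O[Si](C)(C)C(C)(C)C)c(O[Si](C)(C)C(C)(C)C)c1
F4 | step 4 | methyl (S)-5-[3,4-bis(tert-butyldimethylsilyloxy)phenyl]-3-hydroxypentanoate | COC(=O)C[C@@H](O)CCc1ccc(O[Si](C)(C)C(C)(C)C)c(O[Si](C)(C)C(C)(C)C)c1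
F5 | step 4 | (S)-5-[3,4-bis(tert-butyldimethylsilyloxy)phenyl]pentane-1,3-diol | OCC[C@@H](O)CCc1ccc(O[Si](C)(C)C(C)(C)C)c(O[Si](C)(C)C(C)(C)C)c1
F6 | step 4 | (S)-1-bromo-5-[3,4-bis(tert-butyldimethylsilyloxy)phenyl]pentan-3-ol | BrCC[C@@H](O)CCc1ccc(O[Si](C)(C)C(C)(C)C)c(O[Si](C)(C)C(C)(C)C)c1
F7 | step 6 | (3R,6E)-1-(3,4-diacetoxyphenyl)-7-(4-acetoxyphenyl)hept-6-en-3-yl acetate | CC(=O)O[C@H](CC/C=C/c1ccc(OC(C)=O)cc1)CCc1ccc(OC(C)=O)c(OC(C)=O)c1
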